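## The problem

The target is a 20-membered macrocycle in which ring A (C1a–C6a, hydroxyl on C1a) and ring B (C1b–C6b, hydroxyls on C2b and C4b) are joined twice: by a diaryl ether oxygen between C5a and C1b and by an unbranched chain of fourteen methylenes between C3a and C6b. There is no stereocentre, so only regiochemistry and ring size have to be controlled; the stereo elements that arise on the way (one alkene geometry, one transient sp3 carbon) are erased before the end. The ether carbon C1b lies between the C2b oxygen and the C6b chain and is para to a third oxygen, which excludes nucleophilic aromatic substitution and makes a metal-mediated C–O coupling at this position slow. Ring A has an all-meta 1,3,5 pattern with two different oxygens, which electrophilic substitution cannot write and which, from a 5-alkylresorcinol, would require telling two equivalent hydroxyls apart. Unmasked ring B is a 4-aryloxyresorcinol (a hydroxyquinol ether) and is easily oxidised, so its hydroxyls should stay protected until the last operation and be released under neutral, non-oxidising conditions; on the way, the terminal ynol ether is sensitive to acid and water and the cyclobutenone to base and nucleophiles. The enabling feature is that ring A is a 3-aryloxy-5-alkylphenol (OH on C1a, alkyl on C3a, ether oxygen on C5a), exactly the pattern that results when a 3-alkylcyclobutenone is combined with an ynol ether, with C1a–C6a and C4a–C5a as the new bonds. The ether oxygen can therefore arrive already attached to ring B and bonded to an sp carbon, so that no arene C–O coupling is needed. The chain is symmetric about its midpoint, so both halves can come from one C8 building block and be joined by alkene metathesis.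

## Retrosynthesis

**Target 24 from macrocyclic alkene 23.** No skeletal bond is cut. Ring B is carried as its bis(benzyl) ether, so that the hydrogenation that saturates the mid-chain alkene of 23 also frees both hydroxyls. Methyl ethers would need a separate Lewis-acid demethylation on the oxidation-prone product. The forward reaction only has to leave the diaryl ether untouched, which Pd/C hydrogenolysis does.

**23 from diene 22.** The C7–C8 bond at the centre of the fourteen-carbon chain is cut. A cut at the ether would combine the hardest bond with the entropic cost of a 20-membered ring, and a cut next to an arene would demand a macrocyclising cross-coupling. The central cut gives an acyclic precursor with two identical oct-7-enyl arms. The forward ring-closing metathesis must favour cyclisation over oligomerisation, which is a matter of dilution; the alkene geometry is irrelevant.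

**22 from cyclobutenone 5 and ynol ether 17.** Ring A is taken apart at C1a–C6a and C4a–C5a. The neighbouring options, cutting O–C5a or O–C1b, lead back to an Ullmann-type coupling at the hindered, electron-rich C1b phenol and to the desymmetrisation of a resorcinol. The de novo construction avoids both: ring A collapses into a four-carbon ketone and a two-carbon alkyne, and the two fragments are of similar size. The forward benzannulation must be regioselective (oxygen meta to the new OH) and must tolerate two terminal alkenes.

**17 from phenol 11 and trichloroethylene 12, through dichlorovinyl ether 14.** The O–C(sp) bond is cut. An sp carbon is sterically undemanding, so the hindered phenol 11 can be used directly as the nucleophile. The forward sequence is addition of the phenoxide to dichloroacetylene 13 (formed in the flask from 12), then double dehalogenation of 14 with n-BuLi and protonation.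

**11 from aryl bromide 8 and from resorcinol diether 7.** The C1b–O bond is cut and traced back to a C–Br bond, then to a C–H bond. Starting from an already oxygenated 2,4-dialkoxyphenol and adding the chain ortho to the hydroxyl would give poor site control. In 7 the position para to one benzyloxy group and ortho to the other is the most nucleophilic, so bromination should go where the oxygen is needed.

**7 from 1,3-bis(benzyloxy)-5-bromobenzene 6 and Grignard reagent 2.** The C6b–CH2 bond is cut. A Kumada coupling of a primary alkylmagnesium halide with an aryl bromide is direct and uses the same reagent 2 that serves the other fragment.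

**5 from 3-ethoxycyclobutenone 3 and Grignard reagent 2.** The bond between the four-membered ring and the chain is cut. 1,2-Addition to the vinylogous ester followed by acid hydrolysis transposes the carbonyl and gives the 3-alkylcyclobutenone in one operation.

**2 from 8-bromooct-1-ene 1.** The C–Mg bond is traced back to the C–Br bond. One titrated stock solution of 2 supplies both halves of the chain, so the two branches share their only carbon building block.

## Roads not taken

Alternative 1: Ring B would be made last, by cutting C1b–C6b.
- **Key step.** Aqueous KOH would open the macrocyclic 4-pyrone A1 to a 1,3,5-triketone. Its aryloxy-bearing methylene would add across the ring to the far ketone, and dehydration would aromatise ring B and contract the macrocycle from 22 to 20 members, giving A2, the ring A methyl ether of the target.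
- **Merits.** The ether oxygen is attached by simple alkylation of a phenol with a pyronylmethyl halide, so no hindered C–O bond has to be forged. Ring B appears with both hydroxyls free. In these two respects this road is better than the chosen plan, which spends steps 4 to 7 putting an oxygen and a two-carbon unit onto ring B.
- **Weak points.** The triketone has a second aldol mode (the chain methylene next to the far ketone attacking the near ketone), which would give an isomeric resorcinol with an aryloxymethyl side chain, and it can also reclose to the pyrone. Only the higher acidity of the aryloxy-substituted methylene favours the wanted mode. The unsymmetrical macrocyclic pyrone A1 needs its own multistep assembly and macrocyclisation. The electron-rich ring B is born in hot aqueous base, and the ring A methyl ether must still be cleaved with a Lewis acid while ring B is exposed.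
- **Comparison.** The chosen plan sets against this an unambiguous regiochemical outcome, a convergent union of two similar-sized fragments, and a neutral final deprotection.

Alternative 2: Ring B would be functionalised at C6b and C1b in one pot through 3,5-dimethoxybenzyne A3.
- **Key step.** Iodine–magnesium exchange on an ortho-iodoaryl triflate and warming would release A3. The long-chain Grignard reagent would add at the aryne carbon remote from the methoxy group, and the resulting arylmagnesium would be trapped with B(OMe)3 and oxidised to phenol A4.
- **Merits.** Two bonds on ring B are made in one flask with well-understood aryne regiochemistry. For this part it is more economical than steps 3 to 5 of the chosen plan.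
- **Weak points.** A4 must then be closed by forming the diaryl ether as the macrocyclising step, between the doubly ortho-substituted electron-rich phenol and an unactivated aryl chloride. That is the hardest bond of the molecule made under the least favourable circumstances. The chain-bearing Grignard reagent with its aryl chloride needs a linear preparation, and three methyl ethers remain to be cleaved.
- **Comparison.** The chosen plan removes this risk by making the ether bond at an sp carbon before ring A exists and by closing the macrocycle at an unhindered C=C bond.

Alternative 3: Ring B would be built by cutting C5b–C6b and C3b–C4b.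
- **Key step.** With NaOMe, dimethyl malonate would add to the chain-bearing carbon of the macrocyclic aryloxy enone A5, and the methyl ketone enolate would then close onto a malonate ester, giving the cyclohexane-1,3-dione A6 inside the existing 20-membered ring.
- **Merits.** This is a classical, robust resorcinol synthesis with cheap reagents. The ether is made as an α-aryloxy ketone by alkylation. No hazardous intermediate such as dichloroacetylene is involved, which is a real advantage over the chosen plan.
- **Weak points.** A6 is not yet aromatic. Ester hydrolysis, decarboxylation and a dehydrogenation must follow, and three stereocentres are made only to be destroyed. The aryloxy group sits on the ring that is to be aromatised, and its loss as the ring A phenol offers the dione a non-oxidative way to aromatise that would open the macrocycle. Ring A would still need demethylation.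
- **Comparison.** The chosen plan delivers its new arene directly at the right oxidation level and needs two steps after the key step instead of four or more.

Key step: step 8

Assumption: 1,3-bis(benzyloxy)-5-bromobenzene 6 is treated as a catalogue compound; if supply fails it is one benzylation step from 5-bromoresorcinol.

## Route

Step 1
Reactants: 1 8-bromooct-1-ene
Product: 2 oct-7-en-1-ylmagnesium bromide (titrated stock solution in THF, kept under argon)
Conditions: Mg turnings, I2 (cat.), THF, rt → 40 °C
Reagents that add atoms: magnesium, [Mg]
Why: Grignard formation by oxidative insertion of magnesium into a primary C–Br bond; the alkene is too remote from the carbon–magnesium bond for cyclisation, and one solution is prepared for use in steps 2 and 3.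

Step 2
Reactants: 2 oct-7-en-1-ylmagnesium bromide; 3 3-ethoxycyclobut-2-en-1-one
Product: 5 3-(oct-7-en-1-yl)cyclobut-2-en-1-one, via 3-ethoxy-1-(oct-7-en-1-yl)cyclobut-2-en-1-ol 4 (not isolated)
Conditions: THF, –78 → 0 °C; then 1 M HCl (aq), 0 °C → rt
Reagents that add atoms: water, O
Why: Grignard 1,2-addition to the carbonyl of the vinylogous ester, then acid hydrolysis of the enol ether with loss of ethanol and water (a Stork–Danheiser-type carbonyl transposition), is the standard entry to 3-alkylcyclobutenones; the new carbonyl oxygen comes from water.

Step 3
Reactants: 2 oct-7-en-1-ylmagnesium bromide; 6 1,3-bis(benzyloxy)-5-bromobenzene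
Product: 7 1,3-bis(benzyloxy)-5-(oct-7-en-1-yl)benzene
Conditions: Pd(dppf)Cl2 (3 mol %), THF, 50 °C
Reagents that add atoms: none
Why: Kumada coupling of a primary alkyl Grignard reagent with an aryl bromide; the wide bite angle of dppf favours reductive elimination over β-hydride elimination, so the chain should couple without isomerisation, and benzyl ethers and the remote alkene are inert.

Step 4
Reactants: 7 1,3-bis(benzyloxy)-5-(oct-7-en-1-yl)benzene
Product: 8 1,5-bis(benzyloxy)-2-bromo-3-(oct-7-en-1-yl)benzene
Conditions: NBS (1.05 equiv), MeCN, –10 → 0 °C, dark
Reagents that add atoms: N-bromosuccinimide, O=C1CCC(=O)N1Br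
Why: Electrophilic aromatic bromination; the carbon para to one benzyloxy group and ortho to the other is the most activated, whereas the carbon between the two benzyloxy groups is shielded, and a resorcinol diether should react far faster than an isolated terminal alkene under ionic conditions in the dark.

Step 5
Reactants: 8 1,5-bis(benzyloxy)-2-bromo-3-(oct-7-en-1-yl)benzene
Product: 11 2,4-bis(benzyloxy)-6-(oct-7-en-1-yl)phenol, via aryllithium 9 (not isolated), via dimethyl arylboronate 10 (not isolated)
Conditions: n-BuLi, THF, –78 °C; B(OMe)3, –78 °C → rt; then 30% H2O2 (aq), NaOH (aq), 0 °C → rt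
Reagents that add atoms: hydrogen peroxide, OO
Why: Bromine–lithium exchange, borylation and alkaline peroxide oxidation (1,2-shift of the aryl group from boron to oxygen) place the hydroxyl exactly where the bromine was; alkaline peroxide does not epoxidise an unactivated alkene and benzyl ethers survive n-BuLi at –78 °C.

Step 6
Reactants: 11 2,4-bis(benzyloxy)-6-(oct-7-en-1-yl)phenol; 12 trichloroethylene
Product: 14 1,5-bis(benzyloxy)-2-{[(E)-1,2-dichloroethenyl]oxy}-3-(oct-7-en-1-yl)benzene, via dichloroacetylene 13 (not isolated)
Conditions: K2CO3, DMF (degassed), 70 °C, N2, closed vessel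
Reagents that add atoms: none
Why: Base eliminates HCl from trichloroethylene to give dichloroacetylene, to which the phenoxide adds in anti fashion to give the (E)-1,2-dichlorovinyl ether (the established trichloroethylene route to ynol ether precursors); the linear electrophile is indifferent to the two ortho substituents of the phenol.

Step 7
Reactants: 14 1,5-bis(benzyloxy)-2-{[(E)-1,2-dichloroethenyl]oxy}-3-(oct-7-en-1-yl)benzene
Product: 17 1,5-bis(benzyloxy)-2-(ethynyloxy)-3-(oct-7-en-1-yl)benzene, via chloroethynyl aryl ether 15 (not isolated), via lithium aryloxyacetylide 16 (not isolated)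
Conditions: n-BuLi (2.5 equiv), THF, –78 → –40 °C; then H2O, –78 → 0 °C
Reagents that add atoms: none
Why: n-BuLi induces β-elimination of HCl to the chloroalkynyl ether and a second equivalent performs chlorine–lithium exchange to the acetylide, which is protonated to the terminal aryl ynol ether; this is the usual completion of the trichloroethylene ynol ether synthesis, and the product is used without storage.

Step 8
Reactants: 5 3-(oct-7-en-1-yl)cyclobut-2-en-1-one (1.3 equiv); 17 1,5-bis(benzyloxy)-2-(ethynyloxy)-3-(oct-7-en-1-yl)benzene
Product: 22 3-[2,4-bis(benzyloxy)-6-(oct-7-en-1-yl)phenoxy]-5-(oct-7-en-1-yl)phenol, via vinylketene 18 (not isolated), via 4-vinylcyclobutenone 19 (not isolated), via dienylketene 20 (not isolated), via cyclohexa-2,4-dienone 21 (not isolated)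
Conditions: toluene (0.4 M), 80 °C, then 120 °C (sealed tube); then KOH, MeOH, rt
Reagents that add atoms: none
Why: On heating, 5 opens reversibly by 4π electrocyclic cleavage to vinylketene 18, and ynol ether 17, whose terminal CH carbon is made nucleophilic by the oxygen, adds to the ketene C=C in a regiospecific [2+2] cycloaddition that forms C1a–C6a (CH carbon to the ketene carbonyl carbon) and C4a–C5a, giving vinylcyclobutenone 19. A second reversible 4π opening gives dienylketene 20, whose isomer with the vinyl group turned towards the ketene closes by 6π electrocyclisation (re-forming C1a–C2a) to cyclohexadienone 21, and tautomerisation gives phenol 22. This is the Danheiser benzannulation of a 3-alkylcyclobutenone with an ynol ether, here an aryl ether in place of the usual alkyl or silyl ether. Ring A is closed as a six-membered carbocycle by a thermally allowed disrotatory 6π electrocyclisation of a trienoid chain; the macrocycle is not involved. The only stereocentre formed, C4 of 19, is transient and vanishes on ring opening, so no stereocontrol is required. The selectivity needed is regiochemical and is secured by the polarity of the ynol ether, which places the aryloxy group meta to the new hydroxyl and the cyclobutenone alkyl group meta to both. Chemoselectivity rests on the ynol ether being far more reactive towards the ketene than the two isolated terminal alkenes, and an aryl ynol ether has no β-hydrogen for retro-ene loss of ketene. The closing KOH/MeOH treatment returns any product that was O-acylated by surplus vinylketene to the free phenol.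

Step 9
Reactants: 22 3-[2,4-bis(benzyloxy)-6-(oct-7-en-1-yl)phenoxy]-5-(oct-7-en-1-yl)phenol
Product: 23 3^4,3^6-bis(benzyloxy)-2-oxa-1(1,3),3(1,2)-dibenzenacycloheptadecaphan-10-en-1^5-ol (E/Z mixture)
Conditions: second-generation Grubbs catalyst, (H2IMes)(PCy3)Cl2Ru=CHPh (5 mol %), CH2Cl2 (1 mM), 40 °C
Reagents that add atoms: none
Why: Ring-closing metathesis of two unhindered terminal alkenes, driven by loss of ethylene; high dilution favours the unstrained 20-membered ring over oligomers, the free phenol is tolerated by the ruthenium carbene, and the alkene geometry does not matter because the double bond is hydrogenated next.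

Step 10
Reactants: 23 3^4,3^6-bis(benzyloxy)-2-oxa-1(1,3),3(1,2)-dibenzenacycloheptadecaphan-10-en-1^5-ol
Product: 24 2-oxa-1(1,3),3(1,2)-dibenzenacycloheptadecaphane-1^5,3^4,3^6-triol (CNP0173380.0)
Conditions: H2 (1 atm), Pd/C (10% Pd), EtOAc/MeOH, rt
Reagents that add atoms: none
Why: Heterogeneous hydrogenation saturates the disubstituted alkene and hydrogenolyses both aryl benzyl ethers in one operation, while the diaryl ether is inert; the oxidation-prone ring B is thus released under neutral, reducing conditions.

## Compound list

1 | 8-bromooct-1-ene | C=CCCCCCCBr | starting material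
2 | oct-7-en-1-ylmagnesium bromide (THF solution) | C=CCCCCCC[Mg]Br | intermediate
3 | 3-ethoxycyclobut-2-en-1-one | CCOC1=CC(=O)C1 | starting material
4 | 3-ethoxy-1-(oct-7-en-1-yl)cyclobut-2-en-1-ol (racemic; present first as its bromomagnesium alkoxide) | CCOC1=CC(O)(CCCCCCC=C)C1 | intermediate
5 | 3-(oct-7-en-1-yl)cyclobut-2-en-1-one | O=C1C=C(CCCCCCC=C)C1 | intermediate
6 | 1,3-bis(benzyloxy)-5-bromobenzene | Brc1cc(OCc2ccccc2)cc(OCc2ccccc2)c1 | starting material
7 | 1,3-bis(benzyloxy)-5-(oct-7-en-1-yl)benzene | C=CCCCCCCc1cc(OCc2ccccc2)cc(OCc2ccccc2)c1 | intermediate
8 | 1,5-bis(benzyloxy)-2-bromo-3-(oct-7-en-1-yl)benzene | C=CCCCCCCc1cc(OCc2ccccc2)cc(OCc2ccccc2)c1Br | intermediate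
9 | [2,4-bis(benzyloxy)-6-(oct-7-en-1-yl)phenyl]lithium | [Li]c1c(OCc2ccccc2)cc(OCc2ccccc2)cc1CCCCCCC=C | intermediate
10 | dimethyl [2,4-bis(benzyloxy)-6-(oct-7-en-1-yl)phenyl]boronate | COB(OC)c1c(OCc2ccccc2)cc(OCc2ccccc2)cc1CCCCCCC=C | intermediate
11 | 2,4-bis(benzyloxy)-6-(oct-7-en-1-yl)phenol | Oc1c(OCc2ccccc2)cc(OCc2ccccc2)cc1CCCCCCC=C | intermediate
12 | trichloroethylene | ClC=C(Cl)Cl | starting material
13 | dichloroacetylene | ClC#CCl | intermediate
14 | 1,5-bis(benzyloxy)-2-{[(E)-1,2-dichloroethenyl]oxy}-3-(oct-7-en-1-yl)benzene | Cl/C=C(/Cl)Oc1c(OCc2ccccc2)cc(OCc2ccccc2)cc1CCCCCCC=C | intermediate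
15 | 1,5-bis(benzyloxy)-2-[(chloroethynyl)oxy]-3-(oct-7-en-1-yl)benzene | ClC#COc1c(OCc2ccccc2)cc(OCc2ccccc2)cc1CCCCCCC=C | intermediate
16 | lithium [2,4-bis(benzyloxy)-6-(oct-7-en-1-yl)phenoxy]acetylide | [Li]C#COc1c(OCc2ccccc2)cc(OCc2ccccc2)cc1CCCCCCC=C | intermediate
17 | 1,5-bis(benzyloxy)-2-(ethynyloxy)-3-(oct-7-en-1-yl)benzene | C#COc1c(OCc2ccccc2)cc(OCc2ccccc2)cc1CCCCCCC=C | intermediate
18 | 3-methylideneundeca-1,10-dien-1-one (vinylketene) | O=C=CC(=C)CCCCCCC=C | intermediate
19 | 3-[2,4-bis(benzyloxy)-6-(oct-7-en-1-yl)phenoxy]-4-(deca-1,9-dien-2-yl)cyclobut-2-en-1-one (racemic) | O=C1C=C(Oc2c(OCc3ccccc3)cc(OCc3ccccc3)cc2CCCCCCC=C)C1C(=C)CCCCCCC=C | intermediate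
20 | (3E)-3-[2,4-bis(benzyloxy)-6-(oct-7-en-1-yl)phenoxy]-5-methylidenetrideca-1,3,12-trien-1-one (dienylketene; ketenyl and vinyl groups cis) | O=C=C/C(Oc1c(OCc2ccccc2)cc(OCc2ccccc2)cc1CCCCCCC=C)=C\C(=C)CCCCCCC=C | intermediate
21 | 3-[2,4-bis(benzyloxy)-6-(oct-7-en-1-yl)phenoxy]-5-(oct-7-en-1-yl)cyclohexa-2,4-dien-1-one | O=C1C=C(Oc2c(OCc3ccccc3)cc(OCc3ccccc3)cc2CCCCCCC=C)C=C(CCCCCCC=C)C1 | intermediate
22 | 3-[2,4-bis(benzyloxy)-6-(oct-7-en-1-yl)phenoxy]-5-(oct-7-en-1-yl)phenol | Oc1cc(CCCCCCC=C)cc(Oc2c(OCc3ccccc3)cc(OCc3ccccc3)cc2CCCCCCC=C)c1 | intermediate
23 | 3^4,3^6-bis(benzyloxy)-2-oxa-1(1,3),3(1,2)-dibenzenacycloheptadecaphan-10-en-1^5-ol: ring A (5-hydroxy-1,3-phenylene) and ring B (3,5-bis(benzyloxy)-1,2-phenylene) joined by one ether oxygen and a tetradec-7-ene-1,14-diyl chain, E/Z mixture | Oc1cc2cc(c1)Oc1c(OCc3ccccc3)cc(OCc3ccccc3)cc1CCCCCCC=CCCCCCC2 | intermediate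
24 | 2-oxa-1(1,3),3(1,2)-dibenzenacycloheptadecaphane-1^5,3^4,3^6-triol (CNP0173380.0): ring A (5-hydroxy-1,3-phenylene) and ring B (3,5-dihydroxy-1,2-phenylene) joined by one ether oxygen and a tetradecane-1,14-diyl chain | Oc1cc2cc(c1)Oc1c(O)cc(O)cc1CCCCCCCCCCCCCC2 | target

## Step count and risks

Total step count: 10. Longest linear sequence: 9 steps (steps 1 and 3 to 10, from 1 and 6); step 2 is a one-step branch from the common Grignard solution 2 that joins at step 8.

**Step 8 (key step).**
- **Risk.** An aryloxy oxygen donates less strongly than an alkoxy or siloxy oxygen, so capture of vinylketene 18 by 17 may be slow. The ynol ether could then be lost to hydration or oligomerisation at 80–120 °C, or the ketene consumed by dimerisation or by acylating the product phenol, before ring A is formed.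
- **Fallback.** Ring A would be taken ready-made and the ether formed by copper catalysis, setting out from phenol 11 and Grignard reagent 2. Mono-alkylation of 1-(benzyloxy)-3,5-dibromobenzene F1 (used in excess) with 2 under the conditions of step 3 would give 1-(benzyloxy)-3-bromo-5-(oct-7-en-1-yl)benzene F2. Ullmann etherification of F2 with 11 (CuI, picolinic acid, K3PO4, DMSO, 100 °C) would give 1-(benzyloxy)-3-[2,4-bis(benzyloxy)-6-(oct-7-en-1-yl)phenoxy]-5-(oct-7-en-1-yl)benzene F3. Ring-closing metathesis as in step 9 would give the tris(benzyl) macrocycle F4. The hydrogenation of step 10 would remove all three benzyl groups, so the fallback returns to the route at 24.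

**Step 9.**
- **Risk.** Intermolecular metathesis to oligomers may compete with closure of the 20-membered ring. Ruthenium hydride species may also move the terminal double bonds along the chain before closure, giving ring-contracted homologues that cannot be separated after hydrogenation.
- **Fallback.** The ring would be closed by carbonyl coupling, setting out from 22. Lemieux–Johnson cleavage of both terminal alkenes (OsO4 cat., NaIO4, 2,6-lutidine, dioxane/H2O) would give 7-{3-[2,4-bis(benzyloxy)-6-(7-oxoheptyl)phenoxy]-5-hydroxyphenyl}heptanal F5. McMurry coupling of F5 (TiCl3, Zn–Cu couple, DME, reflux, slow addition) would give the same cycloalkene 23, where the route is rejoined.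

**Step 7.**
- **Risk.** The terminal aryl ynol ether may be lost during work-up or purification through hydration to the aryl acetate or through oligomerisation. Excess n-BuLi may begin to metalate a benzylic ether position if the temperature rises.
- **Fallback.** The alkyne terminus would be capped, setting out from 14. The acetylide 16 would be quenched with Me3SiCl instead of water to give {[2,4-bis(benzyloxy)-6-(oct-7-en-1-yl)phenoxy]ethynyl}trimethylsilane F6, which should be stable to chromatography. Benzannulation of F6 with 5 under the conditions of step 8 would give 3-[2,4-bis(benzyloxy)-6-(oct-7-en-1-yl)phenoxy]-5-(oct-7-en-1-yl)-2-(trimethylsilyl)phenol F7, with silicon on C6a. Ipso-protodesilylation (CF3CO2H, CH2Cl2, 0 °C) would return the route to 22.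

**Step 4.**
- **Risk.** Chemoselectivity and site selectivity may be lost: bromine may add to the terminal alkene, or substitution may occur at the carbon between the two benzyloxy groups.
- **Fallback.** The oxygen would be introduced through a formyl group, setting out from 7. Vilsmeier–Haack formylation (POCl3, DMF) at the same ring position would give 2,4-bis(benzyloxy)-6-(oct-7-en-1-yl)benzaldehyde F8. Dakin oxidation (H2O2, cat. H2SO4, MeOH) and hydrolysis of the aryl formate would give phenol 11, so steps 4 and 5 are both bypassed and the route is rejoined at 11.

## Further compounds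

F1 | step 8 | 1-(benzyloxy)-3,5-dibromobenzene | Brc1cc(Br)cc(OCc2ccccc2)c1
F2 | step 8 | 1-(benzyloxy)-3-bromo-5-(oct-7-en-1-yl)benzene | Brc1cc(CCCCCCC=C)cc(OCc2ccccc2)c1
F3 | step 8 | 1-(benzyloxy)-3-[2,4-bis(benzyloxy)-6-(oct-7-en-1-yl)phenoxy]-5-(oct-7-en-1-yl)benzene | C=CCCCCCCc1cc(OCc2ccccc2)cc(Oc2c(OCc3ccccc3)cc(OCc3ccccc3)cc2CCCCCCC=C)c1
F4 | step 8 | 1^5,3^4,3^6-tris(benzyloxy)-2-oxa-1(1,3),3(1,2)-dibenzenacycloheptadecaphan-10-ene (E/Z mixture) | c1ccc(cc1)COc1cc2cc(c1)Oc1c(OCc3ccccc3)cc(OCc3ccccc3)cc1CCCCCCC=CCCCCCC2
F5 | step 9 | 7-{3-[2,4-bis(benzyloxy)-6-(7-oxoheptyl)phenoxy]-5-hydroxyphenyl}heptanal | O=CCCCCCCc1cc(O)cc(Oc2c(OCc3ccccc3)cc(OCc3ccccc3)cc2CCCCCCC=O)c1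
F6 | step 7 | {[2,4-bis(benzyloxy)-6-(oct-7-en-1-yl)phenoxy]ethynyl}trimethylsilane | C[Si](C)(C)C#COc1c(OCc2ccccc2)cc(OCc2ccccc2)cc1CCCCCCC=C
F7 | step 7 | 3-[2,4-bis(benzyloxy)-6-(oct-7-en-1-yl)phenoxy]-5-(oct-7-en-1-yl)-2-(trimethylsilyl)phenol | Oc1cc(CCCCCCC=C)cc(Oc2c(OCc3ccccc3)cc(OCc3ccccc3)cc2CCCCCCC=C)c1[Si](C)(C)C
F8 | step 4 | 2,4-bis(benzyloxy)-6-(oct-7-en-1-yl)benzaldehyde | O=Cc1c(OCc2ccccc2)cc(OCc2ccccc2)cc1CCCCCCC=C
A1 | alternative 1 | macrocyclic 4-pyrone: 2-(aryloxymethyl)-6-alkyl-4H-pyran-4-one whose aryl group (5-methoxy-1,3-phenylene) and C6 are linked by a tetradecane-1,14-diyl chain | COc1cc2cc(c1)OCc1cc(=O)cc(o1)CCCCCCCCCCCCCC2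
A2 | alternative 1 | ring A methyl ether of the target (1^5-methoxy-2-oxa-1(1,3),3(1,2)-dibenzenacycloheptadecaphane-3^4,3^6-diol) | COc1cc2cc(c1)Oc1c(O)cc(O)cc1CCCCCCCCCCCCCC2
A3 | alternative 2 | 3,5-dimethoxybenzyne | COC1=CC(OC)=CC#C1
A4 | alternative 2 | 2-[14-(3-chloro-5-methoxyphenyl)tetradecyl]-4,6-dimethoxyphenol | COc1cc(Cl)cc(CCCCCCCCCCCCCCc2cc(OC)cc(OC)c2O)c1
A5 | alternative 3 | macrocyclic aryloxy enone: 3-aryloxyalk-3-en-2-one whose aryl group (5-methoxy-1,3-phenylene) and C4 are linked by a tetradecane-1,14-diyl chain (alkene geometry not fixed by the plan) | COc1cc2cc(c1)OC(C(C)=O)=CCCCCCCCCCCCCCC2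
A6 | alternative 3 | macrocycle-fused 4-aryloxy-5-alkyl-6-(methoxycarbonyl)cyclohexane-1,3-dione (racemic, trans,trans; one enantiomer drawn) | COc1cc2cc(c1)O[C@H]1C(=O)CC(=O)[C@@H](C(=O)OC)[C@@H]1CCCCCCCCCCCCCC2
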